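**Plan**

The target is a 6-prenyl-1H-indole (ring A, unprimed atoms) whose C3 carries N1' of a second 6-prenylindole (ring B, primed atoms). Because N1' is bonded to C3, C2' and C7a', a 3-aminoindole can bring N1' in and ring B can be grown around it.
Retrosynthesis: N1–H is masked as its SEM derivative; then N1'–C7a', N1'–C2' and C3a'–C3' are cut in one operation, giving amine 9 (ring A with N1'), dihaloarene 13 (benzene part of ring B) and trimethylsilylacetylene 14 (C2' and C3').
The C3–N bond of 9 is traced to a C3 carboxyl group by Curtius rearrangement, and both aryl–prenyl bonds to Stille couplings of aryl bromides with one prenylstannane.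
Forward: ring A is bought intact as a 6-bromoindole-3-carboxylate and the benzene ring of ring B as 4-bromo-2-chloroaniline. Each is prenylated and converted into 9 and 13, the pyrrole of ring B (the only ring made) closes in step 8, and fluoride then frees N1–H.
Stereochemistry: the target has no stereocentre and no double bond with E/Z isomers. The only selectivity to secure is the position of the prenyl group on ring B (C6', not C5'), which the iodine/chlorine pattern of 13 fixes.

Key step: step 8

Remark on the chemistry: N1-alkylated 3-aminoindoles are assumed to be air-sensitive, so amine 9 is stored as its Teoc carbamate 8 and released just before the coupling.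
Abbreviations: prenyl = 3-methylbut-2-en-1-yl; SEM = [2-(trimethylsilyl)ethoxy]methyl; Teoc = 2-(trimethylsilyl)ethoxycarbonyl; DPPA = diphenylphosphoryl azide; TBAF = tetrabutylammonium fluoride; XPhos = 2-dicyclohexylphosphino-2',4',6'-triisopropylbiphenyl.

**Route**

Step 1
Reactants: 1 methyl 6-bromo-1H-indole-3-carboxylate
Product: 2 methyl 6-bromo-1-SEM-1H-indole-3-carboxylate
Conditions: NaH, DMF, 0 °C; SEMCl, 0 °C to rt
Reagents that add atoms: 2-(trimethylsilyl)ethoxymethyl chloride (SEMCl), C[Si](C)(C)CCOCCl
Why: N-alkylation of the indolide anion (the N–H is acidified by the C3 ester) with SEMCl is a standard protection and removes the acidic N–H that would interfere with the Curtius, amination and cyclisation steps.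

Step 2
Reactants: 2 methyl 6-bromo-1-SEM-1H-indole-3-carboxylate; 3 tributyl(3-methylbut-2-en-1-yl)stannane
Product: 4 methyl 6-prenyl-1-SEM-1H-indole-3-carboxylate
Conditions: Pd(PPh3)4 (5 mol%), DMF, 100 °C
Reagents that add atoms: none
Why: Stille coupling of a bromoindole with the prenylstannane is the established way to a linear aryl–prenyl bond, reductive elimination at the unsubstituted allyl terminus giving the 3-methylbut-2-enyl and not the reverse-prenyl isomer, and the ester and SEM group are inert.

Step 3
Reactants: 4 methyl 6-prenyl-1-SEM-1H-indole-3-carboxylate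
Product: 5 6-prenyl-1-SEM-1H-indole-3-carboxylic acid
Conditions: 2 M aq NaOH, MeOH/THF, 65 °C; then 1 M HCl to pH 4, 0 °C
Reagents that add atoms: sodium hydroxide, [Na+].[OH-]
Why: Saponification of the vinylogous carbamate ester needs warm hydroxide but is routine for N-alkylated indole-3-carboxylates, and cold acidification only to pH 4 should avoid decarboxylation of the acid and acid damage to the prenyl and SEM groups.

Step 4
Reactants: 5 6-prenyl-1-SEM-1H-indole-3-carboxylic acid
Product: 8 2-(trimethylsilyl)ethyl N-(6-prenyl-1-SEM-1H-indol-3-yl)carbamate, via acyl azide 6 (not isolated), via isocyanate 7 (not isolated)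
Conditions: DPPA, Et3N, toluene, rt then 90 °C; then 2-(trimethylsilyl)ethanol, 90 °C
Reagents that add atoms: diphenylphosphoryl azide, [N-]=[N+]=NP(=O)(Oc1ccccc1)Oc1ccccc1; 2-(trimethylsilyl)ethanol, C[Si](C)(C)CCO
Why: Curtius rearrangement, in which the acyl azide formed with DPPA loses N2 on heating as the electron-rich indol-3-yl group migrates to nitrogen, and the isocyanate is trapped by the alcohol as a storable Teoc carbamate instead of being hydrolysed to the sensitive amine at this stage.

Step 5
Reactants: 8 2-(trimethylsilyl)ethyl N-(6-prenyl-1-SEM-1H-indol-3-yl)carbamate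
Product: 9 6-prenyl-1-SEM-1H-indol-3-amine
Conditions: TBAF, THF, rt, argon; degassed aqueous work-up, used at once in step 8
Reagents that add atoms: none
Why: Standard Teoc cleavage, in which fluoride attacks silicon and triggers loss of ethylene and CO2, whereas the N1 SEM group needs hot fluoride to fragment and should survive at room temperature, so the oxidation-prone amine exists only just before it is used.

Step 6
Reactants: 10 4-bromo-2-chloroaniline; 3 tributyl(3-methylbut-2-en-1-yl)stannane
Product: 11 2-chloro-4-prenylaniline
Conditions: Pd(PPh3)4 (5 mol%), DMF, 100 °C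
Reagents that add atoms: none
Why: Stille coupling should occur only at the C–Br bond, which adds to zerovalent palladium far faster than the C–Cl bond, and the free aniline does not interfere.

Step 7
Reactants: 11 2-chloro-4-prenylaniline
Product: 13 2-chloro-1-iodo-4-prenylbenzene, via arenediazonium hydrogensulfate 12 (not isolated)
Conditions: NaNO2, aq H2SO4, MeCN, 0 °C; urea; then KI, 0 °C to rt
Reagents that add atoms: potassium iodide, [K+].[I-]
Why: Sandmeyer-type iodination, in which diazotisation at 0 °C and copper-free displacement of N2 by iodide put iodine exactly where the amino group was (para to the prenyl group), and excess nitrous acid is destroyed with urea before KI is added so that the olefin meets neither nitrosating agent nor iodine for long.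

Step 8
Reactants: 9 6-prenyl-1-SEM-1H-indol-3-amine; 13 2-chloro-1-iodo-4-prenylbenzene; 14 trimethylsilylacetylene
Product: 18 6-prenyl-3-(6-prenyl-1H-indol-1-yl)-1-SEM-1H-indole, via aryl silylalkyne 15 (not isolated), via silylalkynyl diarylamine 16 (not isolated), via ethynyl diarylamine 17 (not isolated)
Conditions: Pd(OAc)2 (5 mol%), XPhos (10 mol%), CuI (5 mol%), Cs2CO3, toluene, sealed tube, argon: 13 + 14, 60 °C; then 9, 105 °C; then KOtBu, 80 °C
Reagents that add atoms: none
Why: At 60 °C only the C–I bond of 13 adds oxidatively to the zerovalent palladium–XPhos catalyst, and the copper acetylide of 14 is transferred to that carbon (Sonogashira coupling), so 15 carries the alkyne para to the prenyl group and keeps its chlorine. Once 9 is added and the mixture is heated to 105 °C the same catalyst aminates the C–Cl bond (Buchwald–Hartwig amination), Cs2CO3 being strong enough for an arylamine yet too weak to cleave the C–Si bond, which gives 16. KOtBu then takes the silyl group off as tert-butyl trimethylsilyl ether and the potassium amide of 17 adds to the terminal alkyne carbon in a 5-endo-dig hydroamination that closes the pyrrole of ring B, protonation at C3' finishing 18. The closest known reaction type is the one-pot assembly of indoles from ortho-dihaloarenes, terminal alkynes and primary amines by Sonogashira coupling, aryl amination and hydroamination, combined with the alkoxide-mediated cyclisation of 2-(silylethynyl)anilines to 2,3-unsubstituted indoles. No stereocentre is formed; the selectivity needed is positional and is secured by the halogen pattern of 13, since the carbon that bore iodine becomes C3a' and the one that bore chlorine becomes C7a', which puts the prenyl group at C6' and not at C5'. Holding the alkoxide back until both cross-couplings are over keeps a free terminal alkyne away from the aryl chloride and the palladium catalyst and shortens the time the prenyl groups spend with a strong base, while the SEM group shuts off arylation at N1.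

Step 9
Reactants: 18 6-prenyl-3-(6-prenyl-1H-indol-1-yl)-1-SEM-1H-indole
Product: 20 6-prenyl-3-(6-prenyl-1H-indol-1-yl)-1H-indole, via N-hydroxymethyl indole 19 (not isolated)
Conditions: TBAF, ethylenediamine, THF, 70 °C
Reagents that add atoms: none
Why: Fluoride-induced fragmentation of the SEM group (loss of fluorotrimethylsilane and ethylene, then of formaldehyde from the N-hydroxymethyl intermediate, which ethylenediamine scavenges) is the standard unmasking of SEM-protected indoles and should leave the prenyl groups and the N1'–C3 bond untouched.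

**Compound list**

1 | methyl 6-bromo-1H-indole-3-carboxylate | COC(=O)c1c[nH]c2cc(Br)ccc12 | starting material
2 | methyl 6-bromo-1-{[2-(trimethylsilyl)ethoxy]methyl}-1H-indole-3-carboxylate | COC(=O)c1cn(COCC[Si](C)(C)C)c2cc(Br)ccc12 | intermediate
3 | tributyl(3-methylbut-2-en-1-yl)stannane | CCCC[Sn](CCCC)(CCCC)CC=C(C)C | starting material
4 | methyl 6-(3-methylbut-2-en-1-yl)-1-{[2-(trimethylsilyl)ethoxy]methyl}-1H-indole-3-carboxylate | COC(=O)c1cn(COCC[Si](C)(C)C)c2cc(CC=C(C)C)ccc12 | intermediate
5 | 6-(3-methylbut-2-en-1-yl)-1-{[2-(trimethylsilyl)ethoxy]methyl}-1H-indole-3-carboxylic acid | OC(=O)c1cn(COCC[Si](C)(C)C)c2cc(CC=C(C)C)ccc12 | intermediate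
6 | 6-(3-methylbut-2-en-1-yl)-1-{[2-(trimethylsilyl)ethoxy]methyl}-1H-indole-3-carbonyl azide | [N-]=[N+]=NC(=O)c1cn(COCC[Si](C)(C)C)c2cc(CC=C(C)C)ccc12 | intermediate (not isolated)
7 | 3-isocyanato-6-(3-methylbut-2-en-1-yl)-1-{[2-(trimethylsilyl)ethoxy]methyl}-1H-indole | O=C=Nc1cn(COCC[Si](C)(C)C)c2cc(CC=C(C)C)ccc12 | intermediate (not isolated)
8 | 2-(trimethylsilyl)ethyl N-[6-(3-methylbut-2-en-1-yl)-1-{[2-(trimethylsilyl)ethoxy]methyl}-1H-indol-3-yl]carbamate | C[Si](C)(C)CCOC(=O)Nc1cn(COCC[Si](C)(C)C)c2cc(CC=C(C)C)ccc12 | intermediate
9 | 6-(3-methylbut-2-en-1-yl)-1-{[2-(trimethylsilyl)ethoxy]methyl}-1H-indol-3-amine | Nc1cn(COCC[Si](C)(C)C)c2cc(CC=C(C)C)ccc12 | intermediate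
10 | 4-bromo-2-chloroaniline | Nc1ccc(Br)cc1Cl | starting material
11 | 2-chloro-4-(3-methylbut-2-en-1-yl)aniline | CC(C)=CCc1ccc(N)c(Cl)c1 | intermediate
12 | 2-chloro-4-(3-methylbut-2-en-1-yl)benzenediazonium hydrogensulfate | CC(C)=CCc1ccc([N+]#N)c(Cl)c1.OS(=O)(=O)[O-] | intermediate (not isolated)
13 | 2-chloro-1-iodo-4-(3-methylbut-2-en-1-yl)benzene | CC(C)=CCc1ccc(I)c(Cl)c1 | intermediate
14 | trimethylsilylacetylene | C#C[Si](C)(C)C | starting material
15 | {[2-chloro-4-(3-methylbut-2-en-1-yl)phenyl]ethynyl}trimethylsilane | CC(C)=CCc1ccc(C#C[Si](C)(C)C)c(Cl)c1 | intermediate (not isolated)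
16 | 6-(3-methylbut-2-en-1-yl)-N-{5-(3-methylbut-2-en-1-yl)-2-[(trimethylsilyl)ethynyl]phenyl}-1-{[2-(trimethylsilyl)ethoxy]methyl}-1H-indol-3-amine | CC(C)=CCc1ccc(C#C[Si](C)(C)C)c(Nc2cn(COCC[Si](C)(C)C)c3cc(CC=C(C)C)ccc23)c1 | intermediate (not isolated)
17 | N-[2-ethynyl-5-(3-methylbut-2-en-1-yl)phenyl]-6-(3-methylbut-2-en-1-yl)-1-{[2-(trimethylsilyl)ethoxy]methyl}-1H-indol-3-amine | CC(C)=CCc1ccc(C#C)c(Nc2cn(COCC[Si](C)(C)C)c3cc(CC=C(C)C)ccc23)c1 | intermediate (not isolated)
18 | 6-(3-methylbut-2-en-1-yl)-3-[6-(3-methylbut-2-en-1-yl)-1H-indol-1-yl]-1-{[2-(trimethylsilyl)ethoxy]methyl}-1H-indole | CC(C)=CCc1ccc2c(-n3ccc4ccc(CC=C(C)C)cc43)cn(COCC[Si](C)(C)C)c2c1 | intermediate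
19 | {6-(3-methylbut-2-en-1-yl)-3-[6-(3-methylbut-2-en-1-yl)-1H-indol-1-yl]-1H-indol-1-yl}methanol | CC(C)=CCc1ccc2c(-n3ccc4ccc(CC=C(C)C)cc43)cn(CO)c2c1 | intermediate (not isolated)
20 | 6-(3-methylbut-2-en-1-yl)-3-[6-(3-methylbut-2-en-1-yl)-1H-indol-1-yl]-1H-indole | CC(C)=CCc1ccc2c(-n3ccc4ccc(CC=C(C)C)cc43)c[nH]c2c1 | target

**Step count**

Total steps: 9. Longest linear sequence: 7 steps (steps 1 to 5, 8 and 9); the dihaloarene branch (steps 6 and 7) joins at step 8.

**Steps most likely to fail, with fallbacks**

1. Key coupling (step 8). What may go wrong: early loss of the silyl group followed by oligomerisation of the free alkyne on palladium, stalling of the amination at the hindered ortho-alkynyl chloride, or base-induced migration of the prenyl double bonds into conjugation. The fallback keeps the same three bonds but changes the two-carbon unit to the aldehyde oxidation level and the ring closure to a condensation. It sets out from 13 and 9 and comes back at 18. Iodide 13 is coupled at C–I with (Z)-tributyl(2-ethoxyvinyl)stannane (Pd(PPh3)4, toluene, 90 °C, Stille coupling) to give (Z)-2-chloro-1-(2-ethoxyvinyl)-4-prenylbenzene F1. The chloride of F1 is then aminated with 9 (Pd(OAc)2, XPhos, Cs2CO3, toluene, 105 °C) to give N-[2-((Z)-2-ethoxyvinyl)-5-prenylphenyl]-6-prenyl-1-SEM-1H-indol-3-amine F2. A catalytic amount of pyridinium p-toluenesulfonate in warm toluene should then protonate the enol ether, let N1' add to the oxocarbenium carbon and expel ethanol, which gives 18 without any alkyne or strong base.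

2. Release of the amine (step 5). What may go wrong: oxidative decomposition or self-condensation of the free 3-aminoindole during work-up and transfer. The fallback avoids this amine altogether by bringing ring B in complete and forming the N1'–C3 bond by copper-catalysed N-arylation. It sets out from stannane 3 and comes back at 18. Purchased 6-bromo-1H-indole is coupled with 3 (Pd(PPh3)4, DMF, 100 °C) to give 6-prenyl-1H-indole F3. Part of F3 is protected (NaH, SEMCl, DMF) as 6-prenyl-1-SEM-1H-indole F4 and brominated at C3 (NBS, THF, −78 °C, where the indole reacts far faster than the olefins) to give 3-bromo-6-prenyl-1-SEM-1H-indole F5. Ullmann–Goldberg coupling of F3 with F5 (CuI, trans-N,N'-dimethylcyclohexane-1,2-diamine, K3PO4, toluene, 110 °C) should then give 18.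

3. Iodination through the diazonium salt (step 7). What may go wrong: nitrosation of the trisubstituted olefin, addition of iodine to it, or acid-promoted hydration while the diazonium salt is formed and consumed. The fallback moves the diazonium chemistry ahead of the prenylation. It sets out from 10 and comes back at 15, which is then isolated and enters step 8 at the amination stage. Aniline 10 is diazotised (NaNO2, aq H2SO4, 0 °C) to 4-bromo-2-chlorobenzenediazonium hydrogensulfate F6 and treated with KI to give 4-bromo-2-chloro-1-iodobenzene F7. Sonogashira coupling of F7 with 14 at the iodide (PdCl2(PPh3)2, CuI, Et3N, rt) gives [(4-bromo-2-chlorophenyl)ethynyl]trimethylsilane F8. Stille coupling of F8 with 3 at the bromide (Pd(PPh3)4, DMF, 100 °C) should then give 15.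

Further compounds
F1 | step 8 | (Z)-2-chloro-1-(2-ethoxyvinyl)-4-(3-methylbut-2-en-1-yl)benzene | CCO/C=C\c1ccc(CC=C(C)C)cc1Cl
F2 | step 8 | N-[2-((Z)-2-ethoxyvinyl)-5-(3-methylbut-2-en-1-yl)phenyl]-6-(3-methylbut-2-en-1-yl)-1-{[2-(trimethylsilyl)ethoxy]methyl}-1H-indol-3-amine | CCO/C=C\c1ccc(CC=C(C)C)cc1Nc1cn(COCC[Si](C)(C)C)c2cc(CC=C(C)C)ccc12
F3 | step 5 | 6-(3-methylbut-2-en-1-yl)-1H-indole | CC(C)=CCc1ccc2cc[nH]c2c1
F4 | step 5 | 6-(3-methylbut-2-en-1-yl)-1-{[2-(trimethylsilyl)ethoxy]methyl}-1H-indole | CC(C)=CCc1ccc2ccn(COCC[Si](C)(C)C)c2c1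
F5 | step 5 | 3-bromo-6-(3-methylbut-2-en-1-yl)-1-{[2-(trimethylsilyl)ethoxy]methyl}-1H-indole | CC(C)=CCc1ccc2c(Br)cn(COCC[Si](C)(C)C)c2c1
F6 | step 7 | 4-bromo-2-chlorobenzenediazonium hydrogensulfate | N#[N+]c1ccc(Br)cc1Cl.OS(=O)(=O)[O-]
F7 | step 7 | 4-bromo-2-chloro-1-iodobenzene | Clc1cc(Br)ccc1I
F8 | step 7 | [(4-bromo-2-chlorophenyl)ethynyl]trimethylsilane | C[Si](C)(C)C#Cc1ccc(Br)cc1Cl
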